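I decide to drop the clock and reckon side product B against target, since dividing one rate by the other removes time.

| flask | starting material | partner | remark | time |
|---|---|---|---|---|
| oak | 2 mM | 0.45 equiv | run made earlier |  |
| maple | 2 mM | 0.68 equiv | run made earlier |  |
| flask | 2.0 mM | 0.900 equiv |  | 12 min |

| run | time / min | starting material / % | target / % | side product B / % |
|---|---|---|---|---|
| oak | 2.00 | 0.8 | 77.1 | 12.6 |
| oak | 4.00 | 0.7 | 78.4 | 15.0 |
| oak | 6.00 | 0 | 77.6 | 18.9 |
| oak | 8.00 | 0 | 77.4 | 19.6 |
| oak | 10.0 | 1.7 | 75.9 | 20.2 |
| oak | 12.0 | 0 | 79.2 | 19.6 |
| maple | 2.00 | 0 | 70.2 | 22.8 |
| maple | 4.00 | 0.1 | 71.1 | 28.1 |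
| maple | 6.00 | 0.8 | 68.8 | 26.9 |
| maple | 8.00 | 0.4 | 69.0 | 30.2 |
| maple | 10.0 | 0 | 69.8 | 28.2 |
| maple | 12.0 | 0 | 69.0 | 29.0 |

(readings scatter by 1 percentage point)

- the reaction counts as stopped when no species that holds the starting material changes by six tenths of a point or more over the second half of the time

* at 12 min, what has stopped the reaction, if anything has (the partner has run out first / forward and back rates have come level / all of the starting material has reacted / it is still moving)
* how much of the starting material has reacted by 12 min
* how much target there is at 12 min, in percent of the starting material charged
* how much side product B there is at 12 min, in percent of the starting material charged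

The runs give a ladder. On the fastest rung, starting material reads 0.8% in oak and 0% in maple at 2.00 min, within the scatter of zero, so its contest is decided before the first reading. On the next rung, oak's B still climbs from 12.6% to 18.9% at 6.00 min, while its target stays within scatter, so an unseen species seems to deliver B after the split. On the slowest rung, from 6.00 min to 12.0 min, oak's B reads 18.9% and then 19.6%, and maple's reads 26.9% and then 29.0%, so with a scatter of 1 percentage point these readings cannot say whether B has stopped rising.

So I compare the late readings, averaged from 6.00 min on, and use these averages as estimates of where each run ends. Oak averages 19.6% B and 77.5% target; maple averages 28.6% and 69.2%. I assume that B gained per target gained is proportional to partner left, with partner unread and counted as one per B. Then B equals the partner charge times the complement of exp(−s·target), all as fractions of the charge. Oak gives 0.736 and maple 0.788. Their mean, 0.762, is my selectivity factor: B made per target made, per fraction of partner left.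

For the flask, I let target and B share the whole charge. Straight proportion from maple gives 37.8% B, but the rule lowers it to 35.1%, leaving 64.9% target.

The forecast says all of the starting material has reacted, with conversion 99.7%, target 62% and B 36.5%, taking “B's share proportional to remaining partner”. Its B stands 1.4 points above mine.

The flask gives all of the starting material has reacted, with conversion 100%, target 62.9% and B 36.8%.

    starting material → target (k = 0.0955 s⁻¹)
    partner + intermediate A → side product B (k = 27.8 L mol⁻¹ s⁻¹)
    partner + intermediate B → side product A (k = 1.61 L mol⁻¹ s⁻¹)
    starting material + partner ⇌ intermediate B (K = 215 L mol⁻¹, k = 84.4 L mol⁻¹ s⁻¹)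
    starting material + partner → intermediate A (k = 49.3 L mol⁻¹ s⁻¹)

At 0.0968 min the flask's step to target uses starting material 1.8 times as fast as the step to intermediate A. Half of that second step's turnover is done by 0.0715 min, far earlier than the asked time. Read from the flask's own end, s is 0.836. Carried to the neighbour with 2.20 equiv of partner, my s gives 59.2% B, and that neighbour holds 61.1%.

(All runs come from a simulation on assumed constants.)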